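The ten-membered carbocycle is closed at C6–C7 (germacrane numbering: C6 is the ring carbinol carbon bearing the isovalerate, C7 the ring-fusion carbon bearing C11, C8 the lactone O–CH). The route exploits that C7 is the γ-carbon of the allyl unit C13=C11–C7 hidden in the α-methylene-γ-lactone ring. The precursor is an open chain: a C8-substituted 3-(bromomethyl)butenolide tethered to an enal (C6). CrCl2 turns the bromide into an allylchromium species that adds through C7 to the aldehyde; this one operation closes the ring, sets C6 and C7 under control of C8, and shifts the butenolide double bond out of the ring to the exocyclic methylene.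

Key step: step 13

Remark: germacrane numbering is used for all atoms (ring C1–C10, lactone C11–C13, C14 on C10, C15 on C4); the target is the (3R,6R,7R,8S) trans-fused lactone with 1(10)E and 4E alkenes, and a free O6–H changes the CIP descriptor of C7 from R to S without any change in space.

Step 1
Reactants: 1 acrolein; 2 propargyl bromide
Product: 4 rac-hex-1-en-5-yn-3-ol, via allenylzinc bromide 3 (not isolated)
Conditions: Zn dust, THF/sat. aq. NH4Cl, 0 °C → rt
Reagents that add atoms: none
Why: Zinc-mediated Barbier propargylation: allenylzinc bromide 3 adds 1,2 to the aldehyde with allylic transposition (SE2′) and should give the homopropargylic alcohol as the racemate.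

Step 2
Reactants: 4 rac-hex-1-en-5-yn-3-ol
Product: 5 (S)-hex-1-en-5-yn-3-ol
Conditions: Ti(O-i-Pr)4, D-(−)-diisopropyl tartrate, t-BuOOH (0.6 equiv), 4 Å MS, CH2Cl2, −20 °C
Reagents that add atoms: none
Why: Sharpless kinetic resolution: with D-(−)-tartrate the titanium catalyst epoxidises the (R)-enantiomer of this 1-substituted allyl alcohol much faster, so the (S)-alcohol that carries the future C8 configuration should be left behind.

Step 3
Reactants: 5 (S)-hex-1-en-5-yn-3-ol
Product: 6 (S)-3-(tert-butyldimethylsilyloxy)hex-1-en-5-yne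
Conditions: TBSCl, imidazole, DMF, rt
Reagents that add atoms: tert-butyldimethylsilyl chloride, CC(C)(C)[Si](C)(C)Cl
Why: Standard silylation of a secondary alcohol that leaves the stereocentre untouched and masks the hydroxyl for the organometallic steps.

Step 4
Reactants: 6 (S)-3-(tert-butyldimethylsilyloxy)hex-1-en-5-yne
Product: 8 (2E,5S)-5-(tert-butyldimethylsilyloxy)-3-methylhepta-2,6-dien-1-ol, via alkenyldimethylalane 7 (not isolated)
Conditions: Me3Al, Cp2ZrCl2 (0.25 equiv), CH2Cl2, 0 °C → rt; then n-BuLi, THF, −78 °C; (CH2O)n, −78 °C → rt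
Reagents that add atoms: trimethylaluminium, C[Al](C)C; paraformaldehyde (as formaldehyde), C=O
Why: Negishi zirconium-catalysed carboalumination adds methyl and aluminium syn across the terminal alkyne with aluminium on the terminal carbon, and the derived alanate is hydroxymethylated with retention, which fixes the 1(10)E trisubstituted alkene (C9 trans to C2).

Step 5
Reactants: 8 (2E,5S)-5-(tert-butyldimethylsilyloxy)-3-methylhepta-2,6-dien-1-ol
Product: 9 (3S,5E)-7-bromo-3-(tert-butyldimethylsilyloxy)-5-methylhepta-1,5-diene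
Conditions: CBr4, PPh3, CH2Cl2, 0 °C
Reagents that add atoms: carbon tetrabromide, BrC(Br)(Br)Br
Why: Appel reaction: SN2 displacement of the oxyphosphonium ion by bromide at the primary allylic carbon should proceed without allylic transposition at 0 °C.

Step 6
Reactants: 10 2,2-dimethyl-1,3-dioxan-5-one; 11 RAMP, (R)-1-amino-2-(methoxymethyl)pyrrolidine
Product: 12 RAMP hydrazone of 2,2-dimethyl-1,3-dioxan-5-one
Conditions: 4 Å MS, CH2Cl2, rt
Reagents that add atoms: none
Why: Condensation of the ketone with the Enders RAMP auxiliary gives the hydrazone that will control C3.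

Step 7
Reactants: 12 RAMP hydrazone of 2,2-dimethyl-1,3-dioxan-5-one; 9 (3S,5E)-7-bromo-3-(tert-butyldimethylsilyloxy)-5-methylhepta-1,5-diene
Product: 15 (R)-4-[(2E,5S)-5-(tert-butyldimethylsilyloxy)-3-methylhepta-2,6-dien-1-yl]-2,2-dimethyl-1,3-dioxan-5-one, via lithium azaenolate 13 (not isolated), via alkylated hydrazone 14 (not isolated)
Conditions: t-BuLi, THF, −78 °C; 9, −100 °C → rt; then sat. aq. oxalic acid, Et2O, rt
Reagents that add atoms: water, O
Why: Enders RAMP-hydrazone alkylation: the chelated lithium azaenolate 13 is alkylated by SN2 attack on the allylic bromide from its open face, which should set C3 as R, and two-phase oxalic acid hydrolysis of 14 frees the ketone without loss of the acetonide or the silyl ether.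

Step 8
Reactants: 15 (R)-4-[(2E,5S)-5-(tert-butyldimethylsilyloxy)-3-methylhepta-2,6-dien-1-yl]-2,2-dimethyl-1,3-dioxan-5-one
Product: 16 (E)-2-{(4R)-4-[(2E,5S)-5-(tert-butyldimethylsilyloxy)-3-methylhepta-2,6-dien-1-yl]-2,2-dimethyl-1,3-dioxan-5-ylidene}-N-methoxy-N-methylacetamide
Conditions: Ph3P=CHC(O)N(OMe)Me, toluene, 80 °C
Reagents that add atoms: N-methoxy-N-methyl-2-(triphenylphosphoranylidene)acetamide, CON(C)C(=O)C=P(c1ccccc1)(c1ccccc1)c1ccccc1
Why: Wittig olefination of the activated dialkoxy ketone with a stabilised ylide; allylic 1,3-strain with the C3 substituent places the carbonyl group syn to the unsubstituted C15H2, which is the 4E geometry (C6 cis to C15) of the target.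

Step 9
Reactants: 16 (E)-2-{(4R)-4-[(2E,5S)-5-(tert-butyldimethylsilyloxy)-3-methylhepta-2,6-dien-1-yl]-2,2-dimethyl-1,3-dioxan-5-ylidene}-N-methoxy-N-methylacetamide
Product: 17 (E)-2-{(4R)-4-[(2E,5S)-5-hydroxy-3-methylhepta-2,6-dien-1-yl]-2,2-dimethyl-1,3-dioxan-5-ylidene}-N-methoxy-N-methylacetamide
Conditions: TBAF, AcOH, THF, 0 °C → rt
Reagents that add atoms: none
Why: Fluoride-mediated desilylation, buffered with acetic acid, frees the C8 hydroxyl while the acetonide and the Weinreb amide stay intact.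

Step 10
Reactants: 17 (E)-2-{(4R)-4-[(2E,5S)-5-hydroxy-3-methylhepta-2,6-dien-1-yl]-2,2-dimethyl-1,3-dioxan-5-ylidene}-N-methoxy-N-methylacetamide
Product: 18 (E)-2-{(4R)-4-[(2E,5S)-5-hydroxy-3-methylhepta-2,6-dien-1-yl]-2,2-dimethyl-1,3-dioxan-5-ylidene}acetaldehyde
Conditions: i-Bu2AlH (2.5 equiv), THF, −78 °C; aq. Rochelle salt
Reagents that add atoms: none
Why: Reduction of the Weinreb amide stops at the chelated aluminium hemiaminal, which releases the enal on work-up without over-reduction or conjugate reduction (the first equivalent of hydride is consumed by the free hydroxyl).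

Step 11
Reactants: 18 (E)-2-{(4R)-4-[(2E,5S)-5-hydroxy-3-methylhepta-2,6-dien-1-yl]-2,2-dimethyl-1,3-dioxan-5-ylidene}acetaldehyde; 19 2-(bromomethyl)acrylic acid
Product: 20 (3S,5E)-5-methyl-7-[(4R,5E)-2,2-dimethyl-5-(2-oxoethylidene)-1,3-dioxan-4-yl]hepta-1,5-dien-3-yl 2-(bromomethyl)acrylate
Conditions: DCC, DMAP (cat.), CH2Cl2, 0 °C
Reagents that add atoms: none
Why: Steglich esterification of the secondary allylic alcohol; low temperature and only catalytic DMAP limit SN2′ attack on the bromomethylacrylate.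

Step 12
Reactants: 20 (3S,5E)-5-methyl-7-[(4R,5E)-2,2-dimethyl-5-(2-oxoethylidene)-1,3-dioxan-4-yl]hepta-1,5-dien-3-yl 2-(bromomethyl)acrylate
Product: 21 (5S)-3-(bromomethyl)-5-{(2E)-2-methyl-4-[(4R,5E)-2,2-dimethyl-5-(2-oxoethylidene)-1,3-dioxan-4-yl]but-2-en-1-yl}furan-2(5H)-one
Conditions: second-generation Grubbs catalyst RuCl2(=CHPh)(PCy3)(H2IMes) (10 mol%), CH2Cl2 (5 mM), 40 °C
Reagents that add atoms: none
Why: Ring-closing metathesis between the terminal vinyl group and the acrylate alkene forms the five-membered butenolide (C7=C11), while the two trisubstituted alkenes are too hindered to take part.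

Step 13
Reactants: 21 (5S)-3-(bromomethyl)-5-{(2E)-2-methyl-4-[(4R,5E)-2,2-dimethyl-5-(2-oxoethylidene)-1,3-dioxan-4-yl]but-2-en-1-yl}furan-2(5H)-one
Product: 23 (3R,6R,7S,8S)-6-hydroxy-3,15-(isopropylidenedioxy)germacra-1(10)E,4E,11(13)-trien-12,8-olide, via allylchromium dichloride 22 (not isolated)
Conditions: CrCl2 (8 equiv), THF, rt, 21 added by syringe pump over 10 h (final 2 mM); aq. NH4Cl
Reagents that add atoms: none
Why: Two equivalents of CrCl2 (divalent chromium) reduce the allylic C13–Br bond of 21 to the allylchromium 22 (trivalent chromium), whose γ-carbon C7 adds to the aldehyde carbon C6 through a six-membered chair transition state while the double bond moves from C7=C11 to C11=C13. The closest known reaction type is the Nozaki–Hiyama–Kishi (Barbier-type) allylation, known between 3-(bromomethyl)butenolides and aldehydes and as a macrocyclic closure of ten-membered carbocycles. The ten-membered ring closes by 10-exo-trig addition of C7 to the C6 carbonyl group; attack through C13 would need a twelve-membered ring and does not fit the closed transition state. C7 is controlled by the C8 stereocentre, because the intrinsic preference for attack anti to the C9 substituent and the lower strain of the trans-fused E,E ten-membered ring both direct C6 to the butenolide face opposite to C9, which gives the trans-fused lactone. C6 is controlled by the ring-fixed geometry of the allyl unit (C8 trans to C13 across C7=C11), which in the chair with C5 equatorial gives the anti relation of O6 and C8, that is 6R. The step needs 1,2-addition to the enal and ring closure in preference to oligomerisation; allylchromium reagents add 1,2 and slow addition at 2 mM keeps the concentration of the open-chain reagent low.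

Step 14
Reactants: 23 (3R,6R,7S,8S)-6-hydroxy-3,15-(isopropylidenedioxy)germacra-1(10)E,4E,11(13)-trien-12,8-olide
Product: 24 (3R,6R,7R,8S)-3,15-(isopropylidenedioxy)-6-(3-methylbutanoyloxy)germacra-1(10)E,4E,11(13)-trien-12,8-olide
Conditions: (i-BuCO)2O, DMAP (cat.), pyridine, CH2Cl2, 0 °C → rt
Reagents that add atoms: isovaleric anhydride, CC(C)CC(=O)OC(=O)CC(C)C
Why: DMAP-catalysed acylation of the secondary allylic C6 hydroxyl, run promptly so that migration of the lactone from O8 to O6 cannot compete.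

Step 15
Reactants: 24 (3R,6R,7R,8S)-3,15-(isopropylidenedioxy)-6-(3-methylbutanoyloxy)germacra-1(10)E,4E,11(13)-trien-12,8-olide
Product: 25 (3R,6R,7R,8S)-3,15-dihydroxy-6-(3-methylbutanoyloxy)germacra-1(10)E,4E,11(13)-trien-12,8-olide
Conditions: PPTS (cat.), MeOH, rt
Reagents that add atoms: none
Why: Acid-catalysed transacetalisation to methanol removes the isopropylidene group under conditions that leave the allylic ester and the α-methylene lactone untouched.

Step 16
Reactants: 25 (3R,6R,7R,8S)-3,15-dihydroxy-6-(3-methylbutanoyloxy)germacra-1(10)E,4E,11(13)-trien-12,8-olide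
Product: 26 CNP0317194.1, (3R,6R,7R,8S)-3-hydroxy-6,15-bis(3-methylbutanoyloxy)germacra-1(10)E,4E,11(13)-trien-12,8-olide
Conditions: i-BuCOCl (1.1 equiv), 2,4,6-collidine, CH2Cl2, −78 → −40 °C
Reagents that add atoms: isovaleryl chloride, CC(C)CC(=O)Cl
Why: Selective acylation: the primary allylic C15 hydroxyl reacts far faster with the acid chloride at low temperature than the hindered secondary C3 hydroxyl next to the fully substituted C4.

Compound list

1 | acrolein | C=CC=O | starting material
2 | propargyl bromide (3-bromoprop-1-yne) | C#CCBr | starting material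
3 | allenylzinc bromide | C=C=C[Zn]Br | intermediate
4 | rac-hex-1-en-5-yn-3-ol | C=CC(O)CC#C | intermediate
5 | (S)-hex-1-en-5-yn-3-ol | C=C[C@@H](O)CC#C | intermediate
6 | (S)-3-(tert-butyldimethylsilyloxy)hex-1-en-5-yne | C=C[C@@H](O[Si](C)(C)C(C)(C)C)CC#C | intermediate
7 | dimethyl[(1E,4S)-4-(tert-butyldimethylsilyloxy)-2-methylhexa-1,5-dien-1-yl]alane | C=C[C@@H](O[Si](C)(C)C(C)(C)C)C/C(C)=C/[Al](C)C | intermediate
8 | (2E,5S)-5-(tert-butyldimethylsilyloxy)-3-methylhepta-2,6-dien-1-ol | C=C[C@@H](O[Si](C)(C)C(C)(C)C)C/C(C)=C/CO | intermediate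
9 | (3S,5E)-7-bromo-3-(tert-butyldimethylsilyloxy)-5-methylhepta-1,5-diene | C=C[C@@H](O[Si](C)(C)C(C)(C)C)C/C(C)=C/CBr | intermediate
10 | 2,2-dimethyl-1,3-dioxan-5-one | CC1(C)OCC(=O)CO1 | starting material
11 | RAMP, (R)-1-amino-2-(methoxymethyl)pyrrolidine | COC[C@H]1CCCN1N | starting material
12 | RAMP hydrazone of 10, (R)-N-(2,2-dimethyl-1,3-dioxan-5-ylidene)-2-(methoxymethyl)pyrrolidin-1-amine | COC[C@H]1CCCN1N=C1COC(C)(C)OC1 | intermediate
13 | lithium azaenolate of 12 (N-lithio ene-hydrazide) | COC[C@H]1CCCN1N([Li])C1=COC(C)(C)OC1 | intermediate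
14 | RAMP hydrazone of ketone 15, (4R)-alkylated at C3 | C=C[C@@H](O[Si](C)(C)C(C)(C)C)C/C(C)=C/C[C@H]1OC(C)(C)OCC1=NN1CCC[C@@H]1COC | intermediate
15 | (R)-4-[(2E,5S)-5-(tert-butyldimethylsilyloxy)-3-methylhepta-2,6-dien-1-yl]-2,2-dimethyl-1,3-dioxan-5-one | C=C[C@@H](O[Si](C)(C)C(C)(C)C)C/C(C)=C/C[C@H]1OC(C)(C)OCC1=O | intermediate
16 | (E)-2-{(4R)-4-[(2E,5S)-5-(tert-butyldimethylsilyloxy)-3-methylhepta-2,6-dien-1-yl]-2,2-dimethyl-1,3-dioxan-5-ylidene}-N-methoxy-N-methylacetamide | C=C[C@@H](O[Si](C)(C)C(C)(C)C)C/C(C)=C/C[C@H]1OC(C)(C)OC/C1=C\C(=O)N(C)OC | intermediate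
17 | (E)-2-{(4R)-4-[(2E,5S)-5-hydroxy-3-methylhepta-2,6-dien-1-yl]-2,2-dimethyl-1,3-dioxan-5-ylidene}-N-methoxy-N-methylacetamide | C=C[C@@H](O)C/C(C)=C/C[C@H]1OC(C)(C)OC/C1=C\C(=O)N(C)OC | intermediate
18 | (E)-2-{(4R)-4-[(2E,5S)-5-hydroxy-3-methylhepta-2,6-dien-1-yl]-2,2-dimethyl-1,3-dioxan-5-ylidene}acetaldehyde | C=C[C@@H](O)C/C(C)=C/C[C@H]1OC(C)(C)OC/C1=C\C=O | intermediate
19 | 2-(bromomethyl)acrylic acid | C=C(CBr)C(=O)O | starting material
20 | (3S,5E)-5-methyl-7-[(4R,5E)-2,2-dimethyl-5-(2-oxoethylidene)-1,3-dioxan-4-yl]hepta-1,5-dien-3-yl 2-(bromomethyl)acrylate | C=C[C@@H](OC(=O)C(=C)CBr)C/C(C)=C/C[C@H]1OC(C)(C)OC/C1=C\C=O | intermediate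
21 | (5S)-3-(bromomethyl)-5-{(2E)-2-methyl-4-[(4R,5E)-2,2-dimethyl-5-(2-oxoethylidene)-1,3-dioxan-4-yl]but-2-en-1-yl}furan-2(5H)-one | O=C1O[C@@H](C/C(C)=C/C[C@H]2OC(C)(C)OC/C2=C\C=O)C=C1CBr | intermediate
22 | allylchromium dichloride from 21 (trivalent chromium on C13) | O=C1O[C@@H](C/C(C)=C/C[C@H]2OC(C)(C)OC/C2=C\C=O)C=C1C[Cr](Cl)Cl | intermediate
23 | (3R,6R,7S,8S)-6-hydroxy-3,15-(isopropylidenedioxy)germacra-1(10)E,4E,11(13)-trien-12,8-olide | C=C1C(=O)O[C@H]2C/C(C)=C/C[C@H]3OC(C)(C)OC/C3=C\[C@@H](O)[C@H]12 | intermediate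
24 | (3R,6R,7R,8S)-3,15-(isopropylidenedioxy)-6-(3-methylbutanoyloxy)germacra-1(10)E,4E,11(13)-trien-12,8-olide | C=C1C(=O)O[C@H]2C/C(C)=C/C[C@H]3OC(C)(C)OC/C3=C\[C@@H](OC(=O)CC(C)C)[C@H]12 | intermediate
25 | (3R,6R,7R,8S)-3,15-dihydroxy-6-(3-methylbutanoyloxy)germacra-1(10)E,4E,11(13)-trien-12,8-olide | C=C1C(=O)O[C@H]2C/C(C)=C/C[C@@H](O)/C(CO)=C/[C@@H](OC(=O)CC(C)C)[C@H]12 | intermediate
26 | CNP0317194.1, (3R,6R,7R,8S)-3-hydroxy-6,15-bis(3-methylbutanoyloxy)germacra-1(10)E,4E,11(13)-trien-12,8-olide | C=C1C(=O)O[C@H]2C/C(C)=C/C[C@@H](O)/C(COC(=O)CC(C)C)=C/[C@@H](OC(=O)CC(C)C)[C@H]12 | target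

Total step count: 16.
Longest linear sequence: 15 steps (steps 1–5, then 7–16); step 6 is the one-step side branch to hydrazone 12.

Steps most likely to fail

1. Step 13 (key step). What may go wrong: poor facial selectivity at the aldehyde, because the strain of the forming ten-membered ring (the dioxane has to turn C2 into an axial position) can override the chair transition state. The fallback sets out from 21: the closure is run as described and the alcohol epimeric at C6, (3R,6S,7S,8S)-6-hydroxy-3,15-(isopropylidenedioxy)germacra-1(10)E,4E,11(13)-trien-12,8-olide F1, is taken on. Mitsunobu esterification of F1 with isovaleric acid (PPh3, DIAD, toluene, 0 °C) installs the isovalerate with inversion at C6, so C6 is then set by SN2 displacement instead of by the addition, and the route is rejoined at 24.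

2. Step 12. What may go wrong: deactivation of the catalyst by the allylic bromide and slow closure onto the electron-poor 1,1-disubstituted alkene, so that intermolecular metathesis at the vinyl group takes over. The fallback sets out from 18 and brings in the bromide only after the metathesis. Ethyl 2-(hydroxymethyl)acrylate is silylated (TBSCl, imidazole, DMF) to ethyl 2-{[(tert-butyldimethylsilyl)oxy]methyl}acrylate F2 and saponified (LiOH, THF/H2O) to 2-{[(tert-butyldimethylsilyl)oxy]methyl}acrylic acid F3. Steglich esterification of 18 with F3 should give the silyloxymethyl acrylate ester F4, ring-closing metathesis with the same catalyst the silyloxymethyl butenolide F5, and TBAF/AcOH the hydroxymethyl butenolide F6. Appel bromination (CBr4, PPh3, CH2Cl2, 0 °C) then comes back to the route at 21.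

3. Step 8. What may go wrong: slow addition of the amide-stabilised ylide to the hindered ketone, with epimerisation at C3 through the enol during long heating. The fallback sets out from 15 and reaches the enal through the ester oxidation level. Wittig reaction with ethyl (triphenylphosphoranylidene)acetate at rt, a ylide of known reactivity toward 1,3-dioxan-5-ones, should give the ethyl ester F7. Reduction with i-Bu2AlH (CH2Cl2, −78 °C) gives the allylic alcohol F8, oxidation with MnO2 (CH2Cl2, rt) the silyl-protected enal F9, and TBAF/AcOH comes back to the route at 18.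

Further compounds

F1 | step 13 | (3R,6S,7S,8S)-6-hydroxy-3,15-(isopropylidenedioxy)germacra-1(10)E,4E,11(13)-trien-12,8-olide | C=C1C(=O)O[C@H]2C/C(C)=C/C[C@H]3OC(C)(C)OC/C3=C\[C@H](O)[C@H]12
F2 | step 12 | ethyl 2-{[(tert-butyldimethylsilyl)oxy]methyl}acrylate | C=C(CO[Si](C)(C)C(C)(C)C)C(=O)OCC
F3 | step 12 | 2-{[(tert-butyldimethylsilyl)oxy]methyl}acrylic acid | C=C(CO[Si](C)(C)C(C)(C)C)C(=O)O
F4 | step 12 | (3S,5E)-5-methyl-7-[(4R,5E)-2,2-dimethyl-5-(2-oxoethylidene)-1,3-dioxan-4-yl]hepta-1,5-dien-3-yl 2-{[(tert-butyldimethylsilyl)oxy]methyl}acrylate | C=C[C@@H](OC(=O)C(=C)CO[Si](C)(C)C(C)(C)C)C/C(C)=C/C[C@H]1OC(C)(C)OC/C1=C\C=O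
F5 | step 12 | (5S)-3-{[(tert-butyldimethylsilyl)oxy]methyl}-5-{(2E)-2-methyl-4-[(4R,5E)-2,2-dimethyl-5-(2-oxoethylidene)-1,3-dioxan-4-yl]but-2-en-1-yl}furan-2(5H)-one | O=C1O[C@@H](C/C(C)=C/C[C@H]2OC(C)(C)OC/C2=C\C=O)C=C1CO[Si](C)(C)C(C)(C)C
F6 | step 12 | (5S)-3-(hydroxymethyl)-5-{(2E)-2-methyl-4-[(4R,5E)-2,2-dimethyl-5-(2-oxoethylidene)-1,3-dioxan-4-yl]but-2-en-1-yl}furan-2(5H)-one | O=C1O[C@@H](C/C(C)=C/C[C@H]2OC(C)(C)OC/C2=C\C=O)C=C1CO
F7 | step 8 | ethyl (E)-2-{(4R)-4-[(2E,5S)-5-(tert-butyldimethylsilyloxy)-3-methylhepta-2,6-dien-1-yl]-2,2-dimethyl-1,3-dioxan-5-ylidene}acetate | C=C[C@@H](O[Si](C)(C)C(C)(C)C)C/C(C)=C/C[C@H]1OC(C)(C)OC/C1=C\C(=O)OCC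
F8 | step 8 | (E)-2-{(4R)-4-[(2E,5S)-5-(tert-butyldimethylsilyloxy)-3-methylhepta-2,6-dien-1-yl]-2,2-dimethyl-1,3-dioxan-5-ylidene}ethanol | C=C[C@@H](O[Si](C)(C)C(C)(C)C)C/C(C)=C/C[C@H]1OC(C)(C)OC/C1=C\CO
F9 | step 8 | (E)-2-{(4R)-4-[(2E,5S)-5-(tert-butyldimethylsilyloxy)-3-methylhepta-2,6-dien-1-yl]-2,2-dimethyl-1,3-dioxan-5-ylidene}acetaldehyde | C=C[C@@H](O[Si](C)(C)C(C)(C)C)C/C(C)=C/C[C@H]1OC(C)(C)OC/C1=C\C=O
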